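The ten-membered ring is disconnected at the bond between the ketone carbon C3 and the enone α-carbon C4 (germacranolide numbering; C15 is the CH2OH carbon on C4). An intramolecular Nozaki–Hiyama–Kishi addition of a (Z)-alkenyl iodide at C4 to an aldehyde at C3 closes the carbocycle; oxidation of the carbinol then gives the enone. The step exploits the Z-configured C4=C5 bond and the cis-fused γ-lactone ring (O–C6–C7–C11–C12), which fold the chain so that C3 and C4 meet. The precursor is an open-chain iodo aldehyde already carrying the lactone, the C8 ester and the C6, C7, C8 and C10 stereocentres, built from (R)-linalool.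

Key step: step 16

Remark: atom labels follow germacranolide numbering (ring C1–C10; C11, C12 and C13 are the lactone α-carbon, carbonyl and exo-methylene; C14 is the methyl on C10; C15 the CH2O on C4).
Remark: (R)-(−)-linalool and (R)-2-methylbutanoic acid are taken as commercial single enantiomers.
Remark: the 10-hydroxy-3-ketone of the target may equilibrate with its transannular 3,10-hemiketal; it is drawn as the open form.

Step 1
Reactants: 1 (R)-(−)-linalool
Product: 2 linalool triethylsilyl ether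
Conditions: TESOTf, 2,6-lutidine, CH2Cl2, −78 to 0 °C
Reagents that add atoms: triethylsilyl trifluoromethanesulfonate, CC[Si](CC)(CC)OS(=O)(=O)C(F)(F)F
Why: O-silylation of a hindered tertiary alcohol with a silyl triflate and a pyridine base is routine, and the C10 stereocentre is taken unchanged from the chiral pool.

Step 2
Reactants: 2 linalool triethylsilyl ether
Product: 4 primary alcohol (3R)-3,7-dimethyl-3-(triethylsilyloxy)oct-6-en-1-ol, via B-alkyl-9-BBN adduct 3 (not isolated)
Conditions: 9-BBN, THF, 0 °C to rt; then NaOH, H2O2, 0 °C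
Reagents that add atoms: 9-borabicyclo[3.3.1]nonane, B1C2CCCC1CCC2; hydrogen peroxide, OO
Why: Brown hydroboration–oxidation, in which the bulky borane adds anti-Markovnikov to the monosubstituted vinyl group much faster than to the trisubstituted alkene and oxidation places the oxygen on C8.

Step 3
Reactants: 4 primary alcohol
Product: 5 aldehyde (3R)-3,7-dimethyl-3-(triethylsilyloxy)oct-6-enal
Conditions: Dess–Martin periodinane, CH2Cl2, 0 °C to rt
Reagents that add atoms: none
Why: Dess–Martin oxidation of a primary alcohol to the aldehyde under near-neutral conditions that leave the silyl ether and the alkene intact.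

Step 4
Reactants: 5 aldehyde; 6 ethyl diazoacetate
Product: 7 β-keto ester ethyl (5R)-5,9-dimethyl-3-oxo-5-(triethylsilyloxy)dec-8-enoate
Conditions: SnCl2 (10 mol%), CH2Cl2, rt
Reagents that add atoms: ethyl diazoacetate (6), CCOC(=O)C=[N+]=[N-]
Why: Roskamp homologation, in which Lewis-acid-promoted addition of the diazo ester to the aldehyde is followed by a 1,2-hydride shift with loss of nitrogen to give the β-keto ester directly.

Step 5
Reactants: 7 β-keto ester
Product: 8 β-hydroxy ester ethyl (3R,5R)-3-hydroxy-5,9-dimethyl-5-(triethylsilyloxy)dec-8-enoate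
Conditions: H2 (50 atm), [RuCl(p-cymene)((R)-BINAP)]Cl (1 mol%), EtOH, 50 °C
Reagents that add atoms: none
Why: Noyori asymmetric hydrogenation of a β-keto ester through the ruthenium chelate, in which the (R)-BINAP ligand should direct hydride to the face giving the 3R carbinol (C8) while the isolated trisubstituted alkene is not reduced.

Step 6
Reactants: 8 β-hydroxy ester; 9 tert-butyl bromoacetate
Product: 10 anti-alkylated diester 4-tert-butyl 1-ethyl (2R)-2-[(1R,3R)-1-hydroxy-3,7-dimethyl-3-(triethylsilyloxy)oct-6-en-1-yl]butanedioate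
Conditions: LiN(i-Pr)2 (2.2 equiv), THF, −78 to −20 °C; then 9, DMPU, −78 to −20 °C
Reagents that add atoms: tert-butyl bromoacetate (9), BrCC(=O)OC(C)(C)C
Why: Fráter–Seebach alkylation, in which the chelated lithium alkoxide–enolate is attacked on the face opposite the C9 chain so that the new C7 centre is set anti to the C8 oxygen, and the tert-butyl ester resists lactonisation onto the C8 alkoxide.

Step 7
Reactants: 10 diester; 11 N,O-dimethylhydroxylamine hydrochloride
Product: 12 Weinreb amide tert-butyl (3R,4R,6R)-4-hydroxy-3-[methoxy(methyl)carbamoyl]-6,10-dimethyl-6-(triethylsilyloxy)undec-9-enoate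
Conditions: i-PrMgCl, THF, −20 to 0 °C
Reagents that add atoms: N,O-dimethylhydroxylamine hydrochloride (11), CNOC.Cl
Why: Weinreb amide formation by aminolysis with the chloromagnesium amide, which should be selective for the ethyl ester over the hindered tert-butyl ester and touches no stereocentre.

Step 8
Reactants: 12 Weinreb amide; 13 (R)-2-methylbutanoic acid
Product: 14 C8 ester tert-butyl (3R,4R,6R)-3-[methoxy(methyl)carbamoyl]-6,10-dimethyl-4-{[(2R)-2-methylbutanoyl]oxy}-6-(triethylsilyloxy)undec-9-enoate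
Conditions: DCC, DMAP, CH2Cl2, 0 °C to rt
Reagents that add atoms: (R)-2-methylbutanoic acid (13), CC[C@@H](C)C(=O)O
Why: Steglich esterification acylates the only free hydroxyl (C8) with retention at both stereocentres, so the C8 oxygen is differentiated before the C6 oxygen exists.

Step 9
Reactants: 14 C8 ester; 15 trimethyl(prop-2-yn-1-yloxy)silane
Product: 17 hydroxy ynone tert-butyl (3R,4R,6R)-3-(4-hydroxybut-2-ynoyl)-6,10-dimethyl-4-{[(2R)-2-methylbutanoyl]oxy}-6-(triethylsilyloxy)undec-9-enoate, via TMS-protected ynone 16 (not isolated)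
Conditions: 15, i-PrMgCl, THF, 0 °C; then 14, 0 °C; work-up citric acid, MeOH, 0 °C
Reagents that add atoms: trimethyl(prop-2-yn-1-yloxy)silane (15), C#CCO[Si](C)(C)C
Why: Weinreb ketone synthesis, in which the weakly basic alkynylmagnesium reagent adds once to the amide to give a stable chelate that is far more reactive than the hindered esters, and mild acid frees the ketone and cleaves the labile trimethylsilyl ether.

Step 10
Reactants: 17 hydroxy ynone
Product: 18 propargylic alcohol tert-butyl (3S,4R,6R)-3-[(1R)-1,4-dihydroxybut-2-yn-1-yl]-6,10-dimethyl-4-{[(2R)-2-methylbutanoyl]oxy}-6-(triethylsilyloxy)undec-9-enoate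
Conditions: Ru[(R,R)-TsNCH(Ph)CH(Ph)NH](p-cymene) (3 mol%), i-PrOH, rt
Reagents that add atoms: none
Why: Noyori asymmetric transfer hydrogenation of an alkynyl ketone under base-free conditions, in which the (R,R)-diamine catalyst distinguishes the alkynyl from the alkyl substituent and should set the C6 carbinol (1R in this compound) under catalyst control.

Step 11
Reactants: 18 propargylic alcohol
Product: 20 cis-lactone (1R,3R)-1-[(2R,3R)-2-(3-hydroxyprop-1-yn-1-yl)-5-oxooxolan-3-yl]-3,7-dimethyl-3-(triethylsilyloxy)oct-6-en-1-yl (2R)-2-methylbutanoate, via hydroxy acid 19 (not isolated)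
Conditions: SiO2, toluene, 110 °C
Reagents that add atoms: none
Why: Thermolytic cleavage of the tert-butyl ester on silica unmasks the C12 acid, which lactonises (5-exo-trig acyl substitution) onto the only free γ-hydroxyl at C6, and the cis ring fusion follows from the C6 and C7 configurations set in steps 10 and 6.

Step 12
Reactants: 20 cis-lactone
Product: 22 (Z)-alkenyl iodide (1R,3R)-1-[(2R,3R)-2-[(1Z)-3-hydroxy-2-iodoprop-1-en-1-yl]-5-oxooxolan-3-yl]-3,7-dimethyl-3-(triethylsilyloxy)oct-6-en-1-yl (2R)-2-methylbutanoate, via alkenylstannane 21 (not isolated)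
Conditions: Bu3SnH, [Cp*RuCl]4 (2.5 mol%), CH2Cl2, rt; then I2, 0 °C
Reagents that add atoms: tributyltin hydride, CCCC[SnH](CCCC)CCCC; iodine, II
Why: Hydroxyl-directed ruthenium-catalysed trans-hydrostannation, in which the free C15 hydroxyl steers tin to the proximal alkyne carbon C4 and hydrogen adds anti at C5, followed by stereoretentive iododestannylation so that iodine ends cis to C6.

Step 13
Reactants: 22 (Z)-alkenyl iodide
Product: 23 silyl ether (1R,3R)-1-[(2R,3R)-2-[(1Z)-3-{[tert-butyl(dimethyl)silyl]oxy}-2-iodoprop-1-en-1-yl]-5-oxooxolan-3-yl]-3,7-dimethyl-3-(triethylsilyloxy)oct-6-en-1-yl (2R)-2-methylbutanoate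
Conditions: TBSCl, imidazole, DMF, 0 °C
Reagents that add atoms: tert-butyldimethylsilyl chloride, CC(C)(C)[Si](C)(C)Cl
Why: Standard silylation of the primary allylic alcohol, so that only the C3 carbinol is oxidised in step 17.

Step 14
Reactants: 23 silyl ether
Product: 26 α-methylene lactone (1R,3R)-1-[(2R,3R)-2-[(1Z)-3-{[tert-butyl(dimethyl)silyl]oxy}-2-iodoprop-1-en-1-yl]-4-methylidene-5-oxooxolan-3-yl]-3,7-dimethyl-3-(triethylsilyloxy)oct-6-en-1-yl (2R)-2-methylbutanoate, via Mannich base 24 (not isolated), via methiodide salt 25 (not isolated)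
Conditions: LiN(SiMe3)2 (1.05 equiv), THF, −78 °C; CH2=NMe2+ I−, −78 °C to rt; then MeI, MeOH, rt; then NaHCO3, H2O/CH2Cl2
Reagents that add atoms: N,N-dimethylmethyleneiminium iodide (Eschenmoser's salt), C=[N+](C)C.[I-]; iodomethane, CI
Why: Lactone enolate Mannich reaction with Eschenmoser's salt followed by quaternisation and E1cB elimination, the standard α-methylenation, in which one equivalent of base at −78 °C should deprotonate the lactone α-CH2 in preference to the hindered α-branched ester.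

Step 15
Reactants: 26 α-methylene lactone
Product: 28 iodo aldehyde (1R,3R)-1-[(2R,3R)-2-[(1Z)-3-{[tert-butyl(dimethyl)silyl]oxy}-2-iodoprop-1-en-1-yl]-4-methylidene-5-oxooxolan-3-yl]-3-methyl-6-oxo-3-(triethylsilyloxy)hexyl (2R)-2-methylbutanoate, via secondary ozonide 27 (not isolated)
Conditions: O3, CH2Cl2, −78 °C (Sudan Red 7B end point); then PPh3, −78 °C to rt
Reagents that add atoms: ozone, [O-][O+]=O
Why: Chemoselective ozonolysis, in which the electron-rich trisubstituted alkene reacts far faster than the iodoalkene and the acrylate-type exo-methylene and the dye end point prevents over-oxidation, unmasks the C3 aldehyde.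

Step 16
Reactants: 28 iodo aldehyde
Product: 29 ten-membered allylic alcohol (3aR,4R,6R,10Z,11aS)-10-({[tert-butyl(dimethyl)silyl]oxy}methyl)-9-hydroxy-6-methyl-3-methylidene-2-oxo-6-(triethylsilyloxy)-2,3,3a,4,5,6,7,8,9,11a-decahydrocyclodeca[b]furan-4-yl (2R)-2-methylbutanoate (both C3 epimers)
Conditions: CrCl2 (10 equiv), NiCl2 (0.1 equiv), DMSO/THF, rt, 0.002 M, slow addition of 28
Reagents that add atoms: none
Why: Zerovalent nickel (formed from NiCl2 by CrCl2) inserts into the C4–I bond with retention of the Z geometry, the alkenyl group passes to trivalent chromium, and the alkenylchromium adds to the C3 aldehyde to forge the C3–C4 bond. The closest known reaction type is the intramolecular Nozaki–Hiyama–Kishi alkenyl iodide–aldehyde cyclisation used for medium and large carbocycles. The ten-membered ring closes in a 10-exo-trig mode, the carbonyl oxygen staying outside the ring. The new C3 carbinol centre is not controlled, which is immaterial because step 17 oxidises it. The step needs chemoselectivity (alkenylchromium species add to aldehydes but not to the lactone, the ester or the exo-methylene) and cyclisation over oligomerisation, secured by high dilution with slow addition and by the Z-alkene and cis-fused lactone, which hold C3 and C4 on the same side of the C5–C6–C7 turn.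

Step 17
Reactants: 29 ten-membered allylic alcohol
Product: 30 bis-silylated enone (3aR,4R,6R,10Z,11aS)-10-({[tert-butyl(dimethyl)silyl]oxy}methyl)-6-methyl-3-methylidene-2,9-dioxo-6-(triethylsilyloxy)-2,3,3a,4,5,6,7,8,9,11a-decahydrocyclodeca[b]furan-4-yl (2R)-2-methylbutanoate
Conditions: Dess–Martin periodinane, CH2Cl2, 0 °C to rt
Reagents that add atoms: none
Why: Dess–Martin oxidation should convert both C3 epimers of the allylic alcohol into the single enone without isomerising the Z-alkene or touching the silyl ethers.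

Step 18
Reactants: 30 bis-silylated enone
Product: 31 target CNP0130221.1
Conditions: HF·pyridine, pyridine, THF, 0 °C to rt
Reagents that add atoms: none
Why: Fluoride-mediated desilylation under buffered, non-basic conditions removes the tertiary triethylsilyl and the primary tert-butyldimethylsilyl ethers while sparing the methylene lactone, the enone and the ester.

Compound list
1 | (R)-(−)-linalool, (3R)-3,7-dimethylocta-1,6-dien-3-ol | CC(C)=CCC[C@@](C)(O)C=C | starting material
2 | triethyl{[(3R)-3,7-dimethylocta-1,6-dien-3-yl]oxy}silane | CC(C)=CCC[C@@](C)(O[Si](CC)(CC)CC)C=C | intermediate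
3 | 9-[(3S)-3,7-dimethyl-3-(triethylsilyloxy)oct-6-en-1-yl]-9-borabicyclo[3.3.1]nonane (same spatial arrangement at the silyloxy carbon as in 2) | CC(C)=CCC[C@@](C)(O[Si](CC)(CC)CC)CCB1C2CCCC1CCC2 | intermediate
4 | (3R)-3,7-dimethyl-3-(triethylsilyloxy)oct-6-en-1-ol | CC(C)=CCC[C@@](C)(O[Si](CC)(CC)CC)CCO | intermediate
5 | (3R)-3,7-dimethyl-3-(triethylsilyloxy)oct-6-enal | CC(C)=CCC[C@@](C)(O[Si](CC)(CC)CC)CC=O | intermediate
6 | ethyl diazoacetate | CCOC(=O)C=[N+]=[N-] | starting material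
7 | ethyl (5R)-5,9-dimethyl-3-oxo-5-(triethylsilyloxy)dec-8-enoate | CC(C)=CCC[C@@](C)(O[Si](CC)(CC)CC)CC(=O)CC(=O)OCC | intermediate
8 | ethyl (3R,5R)-3-hydroxy-5,9-dimethyl-5-(triethylsilyloxy)dec-8-enoate | CC(C)=CCC[C@@](C)(O[Si](CC)(CC)CC)C[C@@H](O)CC(=O)OCC | intermediate
9 | tert-butyl bromoacetate | BrCC(=O)OC(C)(C)C | starting material
10 | 4-tert-butyl 1-ethyl (2R)-2-[(1R,3R)-1-hydroxy-3,7-dimethyl-3-(triethylsilyloxy)oct-6-en-1-yl]butanedioate | CC(C)=CCC[C@@](C)(O[Si](CC)(CC)CC)C[C@@H](O)[C@@H](CC(=O)OC(C)(C)C)C(=O)OCC | intermediate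
11 | N,O-dimethylhydroxylamine hydrochloride | CNOC.Cl | starting material
12 | tert-butyl (3R,4R,6R)-4-hydroxy-3-[methoxy(methyl)carbamoyl]-6,10-dimethyl-6-(triethylsilyloxy)undec-9-enoate | CC(C)=CCC[C@@](C)(O[Si](CC)(CC)CC)C[C@@H](O)[C@@H](CC(=O)OC(C)(C)C)C(=O)N(C)OC | intermediate
13 | (R)-2-methylbutanoic acid | CC[C@@H](C)C(=O)O | starting material
14 | tert-butyl (3R,4R,6R)-3-[methoxy(methyl)carbamoyl]-6,10-dimethyl-4-{[(2R)-2-methylbutanoyl]oxy}-6-(triethylsilyloxy)undec-9-enoate | CC(C)=CCC[C@@](C)(O[Si](CC)(CC)CC)C[C@@H](OC(=O)[C@H](C)CC)[C@@H](CC(=O)OC(C)(C)C)C(=O)N(C)OC | intermediate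
15 | trimethyl(prop-2-yn-1-yloxy)silane | C#CCO[Si](C)(C)C | starting material
16 | tert-butyl (3R,4R,6R)-6,10-dimethyl-4-{[(2R)-2-methylbutanoyl]oxy}-6-(triethylsilyloxy)-3-[4-(trimethylsilyloxy)but-2-ynoyl]undec-9-enoate | CC(C)=CCC[C@@](C)(O[Si](CC)(CC)CC)C[C@@H](OC(=O)[C@H](C)CC)[C@@H](CC(=O)OC(C)(C)C)C(=O)C#CCO[Si](C)(C)C | intermediate
17 | tert-butyl (3R,4R,6R)-3-(4-hydroxybut-2-ynoyl)-6,10-dimethyl-4-{[(2R)-2-methylbutanoyl]oxy}-6-(triethylsilyloxy)undec-9-enoate | CC(C)=CCC[C@@](C)(O[Si](CC)(CC)CC)C[C@@H](OC(=O)[C@H](C)CC)[C@@H](CC(=O)OC(C)(C)C)C(=O)C#CCO | intermediate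
18 | tert-butyl (3S,4R,6R)-3-[(1R)-1,4-dihydroxybut-2-yn-1-yl]-6,10-dimethyl-4-{[(2R)-2-methylbutanoyl]oxy}-6-(triethylsilyloxy)undec-9-enoate | CC(C)=CCC[C@@](C)(O[Si](CC)(CC)CC)C[C@@H](OC(=O)[C@H](C)CC)[C@@H](CC(=O)OC(C)(C)C)[C@@H](O)C#CCO | intermediate
19 | (3S,4R,6R)-3-[(1R)-1,4-dihydroxybut-2-yn-1-yl]-6,10-dimethyl-4-{[(2R)-2-methylbutanoyl]oxy}-6-(triethylsilyloxy)undec-9-enoic acid | CC(C)=CCC[C@@](C)(O[Si](CC)(CC)CC)C[C@@H](OC(=O)[C@H](C)CC)[C@@H](CC(=O)O)[C@@H](O)C#CCO | intermediate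
20 | (1R,3R)-1-[(2R,3R)-2-(3-hydroxyprop-1-yn-1-yl)-5-oxooxolan-3-yl]-3,7-dimethyl-3-(triethylsilyloxy)oct-6-en-1-yl (2R)-2-methylbutanoate | CC(C)=CCC[C@@](C)(O[Si](CC)(CC)CC)C[C@@H](OC(=O)[C@H](C)CC)[C@H]1CC(=O)O[C@H]1C#CCO | intermediate
21 | (1R,3R)-1-[(2R,3R)-2-[(1Z)-3-hydroxy-2-(tributylstannyl)prop-1-en-1-yl]-5-oxooxolan-3-yl]-3,7-dimethyl-3-(triethylsilyloxy)oct-6-en-1-yl (2R)-2-methylbutanoate | CC(C)=CCC[C@@](C)(O[Si](CC)(CC)CC)C[C@@H](OC(=O)[C@H](C)CC)[C@H]1CC(=O)O[C@H]1/C=C(/CO)[Sn](CCCC)(CCCC)CCCC | intermediate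
22 | (1R,3R)-1-[(2R,3R)-2-[(1Z)-3-hydroxy-2-iodoprop-1-en-1-yl]-5-oxooxolan-3-yl]-3,7-dimethyl-3-(triethylsilyloxy)oct-6-en-1-yl (2R)-2-methylbutanoate | CC(C)=CCC[C@@](C)(O[Si](CC)(CC)CC)C[C@@H](OC(=O)[C@H](C)CC)[C@H]1CC(=O)O[C@H]1/C=C(/CO)I | intermediate
23 | (1R,3R)-1-[(2R,3R)-2-[(1Z)-3-{[tert-butyl(dimethyl)silyl]oxy}-2-iodoprop-1-en-1-yl]-5-oxooxolan-3-yl]-3,7-dimethyl-3-(triethylsilyloxy)oct-6-en-1-yl (2R)-2-methylbutanoate | CC(C)=CCC[C@@](C)(O[Si](CC)(CC)CC)C[C@@H](OC(=O)[C@H](C)CC)[C@H]1CC(=O)O[C@H]1/C=C(/CO[Si](C)(C)C(C)(C)C)I | intermediate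
24 | 4-[(dimethylamino)methyl] derivative of 23 (Mannich base; oxolane C4 as a mixture of epimers; other centres as in 23) | CC(C)=CCC[C@@](C)(O[Si](CC)(CC)CC)C[C@@H](OC(=O)[C@H](C)CC)[C@H]1C(CN(C)C)C(=O)O[C@H]1/C=C(/CO[Si](C)(C)C(C)(C)C)I | intermediate
25 | trimethylammonium iodide of 24 (methiodide salt; other centres as in 23) | CC(C)=CCC[C@@](C)(O[Si](CC)(CC)CC)C[C@@H](OC(=O)[C@H](C)CC)[C@H]1C(C[N+](C)(C)C)C(=O)O[C@H]1/C=C(/CO[Si](C)(C)C(C)(C)C)I.[I-] | intermediate
26 | (1R,3R)-1-[(2R,3R)-2-[(1Z)-3-{[tert-butyl(dimethyl)silyl]oxy}-2-iodoprop-1-en-1-yl]-4-methylidene-5-oxooxolan-3-yl]-3,7-dimethyl-3-(triethylsilyloxy)oct-6-en-1-yl (2R)-2-methylbutanoate | CC(C)=CCC[C@@](C)(O[Si](CC)(CC)CC)C[C@@H](OC(=O)[C@H](C)CC)[C@H]1C(=C)C(=O)O[C@H]1/C=C(/CO[Si](C)(C)C(C)(C)C)I | intermediate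
27 | secondary ozonide of 26 (3,3-dimethyl-1,2,4-trioxolane in place of the trisubstituted alkene; other centres as in 26) | CC1(C)OOC(CC[C@@](C)(O[Si](CC)(CC)CC)C[C@@H](OC(=O)[C@H](C)CC)[C@H]2C(=C)C(=O)O[C@H]2/C=C(/CO[Si](C)(C)C(C)(C)C)I)O1 | intermediate
28 | (1R,3R)-1-[(2R,3R)-2-[(1Z)-3-{[tert-butyl(dimethyl)silyl]oxy}-2-iodoprop-1-en-1-yl]-4-methylidene-5-oxooxolan-3-yl]-3-methyl-6-oxo-3-(triethylsilyloxy)hexyl (2R)-2-methylbutanoate | O=CCC[C@@](C)(O[Si](CC)(CC)CC)C[C@@H](OC(=O)[C@H](C)CC)[C@H]1C(=C)C(=O)O[C@H]1/C=C(/CO[Si](C)(C)C(C)(C)C)I | intermediate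
29 | (3aR,4R,6R,10Z,11aS)-10-({[tert-butyl(dimethyl)silyl]oxy}methyl)-9-hydroxy-6-methyl-3-methylidene-2-oxo-6-(triethylsilyloxy)-2,3,3a,4,5,6,7,8,9,11a-decahydrocyclodeca[b]furan-4-yl (2R)-2-methylbutanoate (both epimers at the carbinol C9 of this name, which is C3 in germacranolide numbering) | C=C1C(=O)O[C@H]2/C=C(/CO[Si](C)(C)C(C)(C)C)C(O)CC[C@@](C)(O[Si](CC)(CC)CC)C[C@@H](OC(=O)[C@H](C)CC)[C@@H]12 | intermediate
30 | (3aR,4R,6R,10Z,11aS)-10-({[tert-butyl(dimethyl)silyl]oxy}methyl)-6-methyl-3-methylidene-2,9-dioxo-6-(triethylsilyloxy)-2,3,3a,4,5,6,7,8,9,11a-decahydrocyclodeca[b]furan-4-yl (2R)-2-methylbutanoate | C=C1C(=O)O[C@H]2/C=C(/CO[Si](C)(C)C(C)(C)C)C(=O)CC[C@@](C)(O[Si](CC)(CC)CC)C[C@@H](OC(=O)[C@H](C)CC)[C@@H]12 | intermediate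
31 | CNP0130221.1, (3aR,4R,6R,10Z,11aS)-6-hydroxy-10-(hydroxymethyl)-6-methyl-3-methylidene-2,9-dioxo-2,3,3a,4,5,6,7,8,9,11a-decahydrocyclodeca[b]furan-4-yl (2R)-2-methylbutanoate | C=C1C(=O)O[C@H]2/C=C(/CO)C(=O)CC[C@@](C)(O)C[C@@H](OC(=O)[C@H](C)CC)[C@@H]12 | target

Total step count: 18. Longest linear sequence: 18 steps from 1; compounds 6, 9, 11, 13 and 15 are bought.

Steps most likely to fail

Step 16. Intermolecular coupling and protonation of the alkenylchromium may outrun closure of the strained ten-membered ring. The fallback forms the same C3–C4 bond by an intramolecular Stille acylation and sets out from 28. Pinnick oxidation (NaClO2, NaH2PO4, 2-methyl-2-butene, t-BuOH/H2O) would give the iodo carboxylic acid F1. Iodine–tin exchange with (Me3Sn)2 and Pd(PPh3)4 in toluene would give the trimethylstannyl acid F2. 1-Chloro-N,N,2-trimethylprop-1-en-1-amine would convert it under neutral conditions into the acid chloride F3. Slow addition of F3 to Pd2(dba)3 and tri(2-furyl)phosphine in toluene at high dilution should couple the acyl chloride with the alkenylstannane with retention of the Z geometry. This comes back to the route at 30, so that 29 and step 17 are bypassed.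

Step 12. Tin may be delivered to C5 instead of C4, or the tin hydride may add to the other π bonds. The fallback builds the iodoalkene by α-iodination of an enal and sets out from 20. Semi-hydrogenation over Lindlar catalyst (Pd on CaCO3 poisoned with Pb(OAc)2, quinoline, H2) would give the (Z)-allylic alcohol F4. MnO2 would oxidise it to the enal F5. Iodine and pyridine in CH2Cl2 (conjugate addition, iodination, elimination) should give the thermodynamically preferred (Z)-2-iodo enal F6, whatever the geometry of F5. Reduction with NaBH4 and CeCl3·7H2O comes back to the route at 22.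

Step 9. The C8 acyloxy group may be lost by β-elimination from the β-acyloxy ynone, or the acetylide may attack the ester carbonyls. The fallback replaces the ketone by an aldehyde and sets the C6 carbinol by a ligand-controlled alkynylzinc addition; it sets out from 14. Cp2Zr(H)Cl in THF would reduce the Weinreb amide to the aldehyde F7 without touching the esters. The alkynylzinc reagent made from 15 and Et2Zn, added with Ti(OiPr)4 and the BINOL enantiomer that delivers the 1R carbinol, would give the trimethylsilyl ether F8. The citric acid/MeOH work-up of step 9 then comes back to the route at 18, so that 17 and step 10 are bypassed.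

Further compounds
F1 | step 16 | 4-[(2R-configured acyloxy) chain] iodo acid: the C3 carboxylic acid corresponding to aldehyde 28 (all stereocentres and the Z-iodoalkene as in 28) | O=C(O)CC[C@@](C)(O[Si](CC)(CC)CC)C[C@@H](OC(=O)[C@H](C)CC)[C@H]1C(=C)C(=O)O[C@H]1/C=C(/CO[Si](C)(C)C(C)(C)C)I
F2 | step 16 | trimethylstannyl acid: F1 with the iodine replaced by SnMe3 (Z geometry retained) | O=C(O)CC[C@@](C)(O[Si](CC)(CC)CC)C[C@@H](OC(=O)[C@H](C)CC)[C@H]1C(=C)C(=O)O[C@H]1/C=C(/CO[Si](C)(C)C(C)(C)C)[Sn](C)(C)C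
F3 | step 16 | acid chloride of F2 | O=C(Cl)CC[C@@](C)(O[Si](CC)(CC)CC)C[C@@H](OC(=O)[C@H](C)CC)[C@H]1C(=C)C(=O)O[C@H]1/C=C(/CO[Si](C)(C)C(C)(C)C)[Sn](C)(C)C
F4 | step 12 | (1R,3R)-1-[(2S,3R)-2-[(1Z)-3-hydroxyprop-1-en-1-yl]-5-oxooxolan-3-yl]-3,7-dimethyl-3-(triethylsilyloxy)oct-6-en-1-yl (2R)-2-methylbutanoate | CC(C)=CCC[C@@](C)(O[Si](CC)(CC)CC)C[C@@H](OC(=O)[C@H](C)CC)[C@H]1CC(=O)O[C@H]1/C=C\CO
F5 | step 12 | (Z)-enal: F4 with the CH2OH oxidised to CHO | CC(C)=CCC[C@@](C)(O[Si](CC)(CC)CC)C[C@@H](OC(=O)[C@H](C)CC)[C@H]1CC(=O)O[C@H]1/C=C\C=O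
F6 | step 12 | (Z)-2-iodo enal: 22 with the CH2OH at the aldehyde level (iodine cis to the lactone carbon) | CC(C)=CCC[C@@](C)(O[Si](CC)(CC)CC)C[C@@H](OC(=O)[C@H](C)CC)[C@H]1CC(=O)O[C@H]1/C=C(/C=O)I
F7 | step 9 | tert-butyl (3R,4R,6R)-3-formyl-6,10-dimethyl-4-{[(2R)-2-methylbutanoyl]oxy}-6-(triethylsilyloxy)undec-9-enoate | CC(C)=CCC[C@@](C)(O[Si](CC)(CC)CC)C[C@@H](OC(=O)[C@H](C)CC)[C@@H](CC(=O)OC(C)(C)C)C=O
F8 | step 9 | 4-O-trimethylsilyl ether of 18 (all stereocentres as in 18) | CC(C)=CCC[C@@](C)(O[Si](CC)(CC)CC)C[C@@H](OC(=O)[C@H](C)CC)[C@@H](CC(=O)OC(C)(C)C)[C@@H](O)C#CCO[Si](C)(C)C
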